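**Catalyst's price.** 10.6 target per catalyst charged, the turnover number at equal charges of starting material and second substrate, is the last west and south readings, averaged, over their loading.

| flask | starting material | second substrate | free catalyst | remark | time |
|---|---|---|---|---|---|
| west | 0.38 M | 1 equiv | 3.9 mol% | run made earlier |  |
| south | 1.3 M | 1 equiv | 3.9 mol% | run made earlier |  |
| north-east | 1 M | 0.43 equiv | 3.9 mol% | run made earlier |  |
| midnight | 0.60 M | 0.250 equiv | 15 mol% |  | 2.5 min |
| dawn | 1.0 M | 1.00 equiv | 3.9 mol% |  | 2.5 min |
| spring | 0.60 M | 1.00 equiv | 1.2 mol% |  | 2.5 min |
| noon | 0.30 M | 0.330 equiv | 6 mol% |  | 2.5 min |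

| run | time / min | target / % |
|---|---|---|
| west | 0.200 | 19.1 |
| west | 0.667 | 34.2 |
| west | 1.33 | 40.7 |
| west | 2.00 | 41.2 |
| west | 2.50 | 41.1 |
| south | 0.200 | 32.5 |
| south | 0.667 | 40.9 |
| south | 1.33 | 41.5 |
| south | 2.00 | 42.3 |
| south | 2.50 | 41.9 |
| north-east | 0.200 | 40.7 |
| north-east | 0.667 | 67.8 |
| north-east | 1.33 | 78.8 |
| north-east | 2.00 | 81.6 |
| north-east | 2.50 | 84.4 |

(scatter of a reading: 0.5 percentage points)

1. ranking by amount of target, in percent of the starting material charged, from high to low, at 2.5 min (midnight / dawn / spring / noon)
2. the same order at 8.0 s (midnight / dawn / spring / noon)
3. the amount of target, in percent of the starting material charged of the flask you put first, at 2.5 min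
4. the amount of target, in percent of the starting material charged of the flask you put last, at 2.5 min

**Opening balance.** West stands at 41.1% and south at 41.9%, though south holds 3.42 times the concentration, and 58.9% of west's starting material has not appeared as target. A stop that ignores concentration at equal loading suggests a loss counted per turnover, not per minute, which makes the catalyst the limiting reagent of these runs.

**Entries.** Starting material and second substrate draw on the same free catalyst, so target per catalyst lost should follow the ratio of their charges. Replacing that drifting ratio by its opening value gives the budget, the turnover number times the loading over the equivalents of second substrate, as a fraction of the starting charge. North-east is the test: its budget is 96.5%, and its readings, still climbing, have reached 84.4%.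

**Closing entries.** My reckoning books dawn at 41.5% and spring at 12.8%, while midnight's budget is 6.38 charges and noon's 1.93, so both can finish. West's first reading puts noon's half-life near 0.538 min, well inside 2.5 min, so I rank midnight, noon, dawn, spring. At 8.0 s I put dawn ahead of noon as a judgement, on the ground that dawn holds more catalyst per litre.

**The forecast.** It gives midnight > noon > dawn > spring at 2.5 min and midnight > dawn > noon > spring at 8.0 s, with 99.5% on top and 12.7% at the bottom, against my 12.8%, on the ground that “the catalyst dies by turnover on the second substrate”.

**The result.** The flasks rank midnight > noon > dawn > spring at 2.5 min and midnight > dawn > noon > spring at 8.0 s, with midnight at 100% and spring at 13.5%.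

    starting material + free catalyst ⇌ catalyst intermediate A (K = 0.843 /M, k = 1.73 /M/s)
    catalyst intermediate A → free catalyst + target (k = 34.6 /s)
    second substrate + free catalyst ⇌ catalyst intermediate B (K = 1.33 /M, k = 1.46 /M/s)
    catalyst intermediate B → free catalyst + second product (k = 3.81 /s)
    catalyst intermediate B → spent catalyst (k = 0.528 /s)

At equal concentrations of the two substrates, these constants form 11.5 target per spent catalyst, and spring, holding 86.5% of its starting material and 90.1% of its second substrate at the end, paid 11.3 per catalyst charged. The budget put spring at 12.8% against 13.5%, and it had midnight losing 15.7% of its catalyst, while midnight's spent catalyst stands at 20.3%.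

(The runs were generated by integration for an exercise, noise included.)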